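Readings and results were generated by integration on assumed constants.

As the chemist charging the next flask, I had two things to settle: how much second substrate to give it and how long to leave it. Saturday's run had 0.67 equiv and Wednesday's 1.5 equiv, with the other charges equal.

| setting | Saturday's | Wednesday's | flask |
|---|---|---|---|
| starting material | 0.40 M | 0.40 M | 0.40 M |
| second substrate | 0.67 equiv | 1.5 equiv | 1.00 equiv |
| coupling partner | 0.95 equiv (in portions, 4) | 0.95 equiv (in portions, 4) | 0.950 equiv (in portions, 4) |
| free catalyst | 3.9 mol% | 3.9 mol% | 3.9 mol% |
| impurity | 2.9 mM | 2.9 mM | 2.9 mM |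
| remark | run made earlier; portions every 3.0 h | run made earlier; portions every 3.0 h | the portions of coupling partner follow each other after 3.0 h, the first at the start |
| time |  |  | 40 h |

| run | time / h | starting material / % | target / % |
|---|---|---|---|
| Saturday's | 3.00 | 97.3 | 1.2 |
| Saturday's | 5.00 | 94.8 | 2.0 |
| Saturday's | 8.00 | 92.3 | 5.9 |
| Saturday's | 12.0 | 87.1 | 11.5 |
| Saturday's | 15.0 | 83.1 | 13.4 |
| Saturday's | 25.0 | 74.0 | 23.8 |
| Saturday's | 40.0 | 68.0 | 30.8 |
| Wednesday's | 3.00 | 97.8 | 1.0 |
| Wednesday's | 5.00 | 96.8 | 1.6 |
| Wednesday's | 8.00 | 95.5 | 4.1 |
| Wednesday's | 12.0 | 92.2 | 7.3 |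
| Wednesday's | 15.0 | 89.8 | 9.7 |
| Wednesday's | 25.0 | 84.5 | 14.0 |
| Wednesday's | 40.0 | 82.4 | 15.9 |

(each reading ± 0.5 percentage points)

- the reaction counts as stopped when no species that holds the starting material changes by six tenths of a point or more over the second half of the time

- the state of affairs at 40 h: stopped, and by what, or still going (all of the starting material has reacted / no working catalyst is left / the coupling partner has run out first / it is still moving / forward and back rates have come level)
- conversion of starting material at 40 h
- amount of target at 40 h, in percent of the starting material charged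

I counted turnovers. Saturday's run at 40.0 h gave 7.90 turnovers. This count N, target made per free catalyst charged, is the turnover number, here read from a reading with its scatter. Wednesday's N was about half of Saturday's, so N fell as [second substrate] rose.

I wanted to see whether N follows a smooth line before changing anything else. So I charged 1.00 equiv of second substrate, the geometric middle of the two runs, and left the other charges as they were:

N(Saturday's) = 30.8% / 3.9 mol% = 7.90

N(Wednesday's) = 15.9% / 3.9 mol% = 4.08

N(flask) = sqrt(N(Saturday's) × N(Wednesday's)) = 5.67

target = N(flask) × 3.9 mol% = 22.1%

The same middle of the two conversions gave me 23.7%. Wednesday's run still gained 1.9 percentage points of target from 25.0 h to 40.0 h, so I left the flask the full 40 h and expected it to be still moving.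

The forecast, a shade above my target figure, gave it is still moving, 24% conversion and 22.3% target, in the words “Between 20 and 40 h the flask should still change by several points”.

The flask gave: it is still moving, 24.3% conversion and 23.0% target.

    starting material + free catalyst ⇌ catalyst intermediate A (K = 23.0 M⁻¹, k = 73.0 M⁻¹ h⁻¹)
    coupling partner + catalyst intermediate A → free catalyst + target (k = 2.50 M⁻¹ h⁻¹)
    second substrate + free catalyst ⇌ catalyst intermediate B (K = 210 M⁻¹, k = 31.0 M⁻¹ h⁻¹)
    coupling partner + catalyst intermediate B → free catalyst + second product (k = 8.70 M⁻¹ h⁻¹)
    free catalyst + impurity → spent catalyst (k = 14000 M⁻¹ h⁻¹)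

That target is a count of 5.90 turnovers. At 40.0 h the flask held 11% of its coupling partner against 76% of its starting material. My middle count belongs to 0.950 equiv of coupling partner: at 1.07 equiv, other charges held, target had moved by 5 points, and a run there would break it. The neighbouring flask with 3.80 equiv of coupling partner made 99.9% target at 40.0 h, a count of 25.6, more than Saturday's 7.90.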